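**Strategy.** Everything rests on cutting ring C of the upper fisetinidol unit at C3–C4 and O1–C2. The handle is that its C3–O bond and its C4–ring D bond point to the same side of ring C, while O7 of ring D (the catechin benzo ring) neighbours the linking carbon C8; this is the geometry a temporary O7–Si–C3 tether needs. In one operation a ring A ortho-quinone methide adds the tethered (E)-styrylsilane, closing ring C and an oxasilinane and setting C2, C3 and C4. The precursor is a catechin C8 benzhydrol with a free ring A phenol, the O7 silyl tether and a C6 bromine that blocks this carbon and later anchors the lower unit.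

Key step: step 11

Labels: flavan numbering is used in each unit. Upper fisetinidol unit: rings A (benzo), B (catechol), C (pyran). Catechin unit: rings D (benzo), E (catechol), F (pyran). Lower fisetinidol unit: rings G (benzo), H (catechol), I (pyran). Bn = benzyl.

Assumption: the antipode of the pyridine–oxazoline ligand (step 15) is assigned by analogy with related additions; if the sense is opposite, the other antipode of the catalyst is used.

Remark: the boronate for the lower unit must be the (2S)-flav-3-ene. It has the spatial arrangement of a (2R)-flavan-3-ol; the descriptor changes only when C3 gains oxygen in step 19.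

Step 1
Reactants: 1 (+)-catechin
Product: 3 penta-O-benzyl-(+)-catechin (benzyl on O3 O5 O7 O3' O4'), via tetrabenzyl ether 2 (not isolated)
Conditions: BnBr, K2CO3, DMF, rt; then NaH, BnBr, n-Bu4NI (cat.), 0 °C → rt
Reagents that add atoms: benzyl bromide, BrCc1ccccc1
Why: Williamson etherification, the four phenols reacting first with carbonate and the C3 alkoxide afterwards with hydride, with no bond to C2 or C3 broken.

Step 2
Reactants: 3 penta-O-benzyl-(+)-catechin
Product: 4 8-bromo-penta-O-benzylcatechin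
Conditions: NBS (1.0 equiv), CH2Cl2, −78 → 0 °C
Reagents that add atoms: N-bromosuccinimide, O=C1CCC(=O)N1Br
Why: Electrophilic aromatic bromination, which on 5,7-dialkoxyflavans goes to C8 ahead of C6.

Step 3
Reactants: 4 8-bromo-penta-O-benzylcatechin
Product: 6 8-formyl-penta-O-benzylcatechin, via 8-lithio arene 5 (not isolated)
Conditions: n-BuLi, THF, −78 °C; DMF, −78 → 0 °C; aq NH4Cl
Reagents that add atoms: N,N-dimethylformamide, CN(C)C=O; n-butyllithium, [Li]CCCC (its lithium stays only in 5)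
Why: Bromine–lithium exchange followed by formylation with DMF (Bouveault aldehyde synthesis), the aryllithium being stable at −78 °C.

Step 4
Reactants: 6 8-formyl-penta-O-benzylcatechin
Product: 7 8-formyl-3,5,3',4'-tetra-O-benzylcatechin (7-OH free)
Conditions: BCl3 (1.1 equiv), CH2Cl2, −78 °C; aq NaHCO3
Reagents that add atoms: none
Why: Chelation-controlled Lewis-acid ether cleavage, in which boron bound to the formyl oxygen activates only the neighbouring O7 benzyl ether and chloride cuts its primary benzylic C–O bond at −78 °C while the other benzyl ethers and ring F stay.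

Step 5
Reactants: 7 8-formyl-3,5,3',4'-tetra-O-benzylcatechin
Product: 8 6-bromo-8-formyl-3,5,3',4'-tetra-O-benzylcatechin (7-OH free)
Conditions: NBS (1.0 equiv), CH2Cl2, −20 → 0 °C, dark
Reagents that add atoms: N-bromosuccinimide, O=C1CCC(=O)N1Br
Why: Electrophilic aromatic bromination ortho to the free phenol at C6, the only open and most activated position of ring D, which installs the spectator bromine that shields C6 in step 11 and is the coupling handle of step 18.

Step 6
Reactants: 9 3,4-bis(benzyloxy)benzaldehyde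
Product: 10 1,2-bis(benzyloxy)-4-ethynylbenzene
Conditions: dimethyl (1-diazo-2-oxopropyl)phosphonate, K2CO3, MeOH/THF, rt
Reagents that add atoms: dimethyl (1-diazo-2-oxopropyl)phosphonate, CC(=O)C(=[N+]=[N-])P(=O)(OC)OC
Why: Seyferth–Gilbert homologation in its Ohira–Bestmann form, which converts an aryl aldehyde into the terminal alkyne under mild base.

Step 7
Reactants: 10 1,2-bis(benzyloxy)-4-ethynylbenzene; 11 chlorodiisopropylsilane
Product: 12 (E)-[2-(3,4-bis(benzyloxy)phenyl)ethenyl]chlorodiisopropylsilane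
Conditions: Pt2[(CH2=CHSiMe2)2O]3 (zerovalent platinum, 0.5 mol %), P(t-Bu)3 (1 mol %), THF, 50 °C; volatiles removed, crude 12 used directly
Reagents that add atoms: none
Why: Platinum-catalysed hydrosilylation of a terminal alkyne is a syn addition that, with a bulky phosphine on platinum, puts silicon on the terminal carbon, so the (E)-beta-styrylsilane should form with the Si–Cl bond kept for step 8.

Step 8
Reactants: 8 6-bromo-8-formyl-3,5,3',4'-tetra-O-benzylcatechin; 12 (E)-styryl(chloro)diisopropylsilane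
Product: 13 6-bromo-8-formyl-3,5,3',4'-tetra-O-benzylcatechin 7-O-{(E)-[2-(3,4-bis(benzyloxy)phenyl)ethenyl]diisopropylsilyl} ether
Conditions: imidazole, DMAP (cat.), DMF, rt → 40 °C
Reagents that add atoms: none
Why: O-silylation of a phenol by a chlorosilane under nucleophilic catalysis, which is routine for 2,6-disubstituted phenols with triisopropylsilyl-type chlorides and does not touch the aldehyde.

Step 9
Reactants: 14 4-bromoresorcinol
Product: 15 5-(benzyloxy)-2-bromophenol
Conditions: BnBr (1.0 equiv), K2CO3 (1.0 equiv), acetone, rt; regioisomer and dibenzyl ether removed on silica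
Reagents that add atoms: benzyl bromide, BrCc1ccccc1
Why: Williamson mono-etherification, which should go mainly to the hydroxyl para to bromine because it is the less hindered one and is not engaged in an O–H···Br contact.

Step 10
Reactants: 13 silyl ether aldehyde; 15 5-(benzyloxy)-2-bromophenol
Product: 17 [6-bromo-7-O-silyl-3,5,3',4'-tetra-O-benzylcatechin-8-yl][4-(benzyloxy)-2-hydroxyphenyl]methanol (silyl = the styryl(diisopropyl)silyl group of 13; both carbinol epimers), via dilithio phenoxide 16 (not isolated)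
Conditions: 15 (1.3 equiv), n-BuLi (2.7 equiv), Et2O, 0 °C → rt; then 13 in THF, −78 °C; aq NH4Cl at −78 °C; silica deactivated with Et3N
Reagents that add atoms: n-butyllithium, [Li]CCCC (its lithium stays only in 16)
Why: 1,2-Addition of an aryllithium to an aldehyde, where 16 (from O–H deprotonation and bromine–lithium exchange) adds to the formyl group faster than it exchanges with the hindered C6 bromide, the cold quench suppresses silicon migration from O7 to the new alkoxide, and the carbinol epimers converge because this carbon becomes planar in step 11.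

Step 11
Reactants: 17 benzhydrol precursor
Product: 19 cycloadduct with the upper unit as a 2,3-trans-3,4-cis 7,3',4'-tri-O-benzylflavan whose C3 carries Si(i-Pr)2 bonded to O7 of ring D (6-bromo-3,5,3',4'-tetra-O-benzylcatechin attached at C8), via ortho-quinone methide 18 (not isolated)
Conditions: TRIP [3,3'-bis(2,4,6-triisopropylphenyl)-1,1'-binaphthyl-2,2'-diyl hydrogen phosphate] (10 mol %, enantiomer chosen for the configuration of 19), 4 Å MS, PhMe (0.005 M), −20 → 0 °C
Reagents that add atoms: none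
Why: Proposed new method: the phosphoric acid ionises the benzhydrol with help of the free ring A phenol to the ortho-quinone methide 18, whose methide carbon (C4) is attacked by the silicon-bearing alkene carbon while O1 closes on the carbon that is benzylic to ring B and beta to silicon, an asynchronous inverse-demand hetero-Diels–Alder addition; the closest known reactions are the intramolecular oxadiene cycloadditions of ortho-allyloxy-benzylidene compounds (domino Knoevenagel–hetero-Diels–Alder) and Brønsted-acid-catalysed [4+2] additions of ortho-quinone methides to electron-rich styrenes. Ring C closes in the [4+2] mode through the C3–C4 and O1–C2 bonds, and the 1,2-oxasilinane closes through the same C3–C4 bond as a 6-exo-trig attack on the methide carbon. The short tether through C7 and C8 of ring D should permit only the cis-fused transition state, which sets C3 and C4 cis; the (E)-alkene geometry is carried suprafacially into the C2/C3 trans relation; the face of the planar methide relative to the catechin stereocentres, and so the absolute sense at C2, C3 and C4, is left to the chiral phosphate bound at the quinone methide oxygen. Regioselectivity is secured twice, by the beta-silicon effect and by ring B, and chemoselectivity by the C6 bromine, which shuts off arylation of the quinone methide by ring D of a second molecule, together with high dilution. Sieves, low temperature and a weak acid are chosen to keep the beta-silyl cation from losing silicon before O1 closes.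

Step 12
Reactants: 19 cycloadduct
Product: 20 6-bromo-[7,3',4'-tri-O-benzylfisetinidol]-(4β→8)-[3,5,3',4'-tetra-O-benzylcatechin] (upper 3-OH and ring D 7-OH free)
Conditions: H2O2 (30 % aq, excess), KF, KHCO3, THF/MeOH, 0 °C → rt
Reagents that add atoms: hydrogen peroxide, OO
Why: Tamao oxidation, in which hydroperoxide adds to the oxygen-substituted silicon and C3 migrates to oxygen with retention, so the new 3-hydroxyl stays cis to ring D and trans to ring B while the Si–O7 bond is hydrolysed; buffered peroxide in excess at or below room temperature is chosen so that oxidation outruns beta-elimination of the O1 aryloxide.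

Step 13
Reactants: 20 diol
Product: 21 6-bromo-nona-O-benzyl-fisetinidol-(4β→8)-catechin
Conditions: NaH, BnBr, n-Bu4NI (cat.), DMF, 0 °C → rt
Reagents that add atoms: benzyl bromide, BrCc1ccccc1
Why: Williamson etherification of the phenoxide and the secondary alkoxide, with no acidic C–H to epimerise.

Step 14
Reactants: 22 7-hydroxychromone
Product: 23 7-(benzyloxy)chromone
Conditions: BnBr, K2CO3, acetone, 50 °C
Reagents that add atoms: benzyl bromide, BrCc1ccccc1
Why: Williamson etherification of the phenol under carbonate, mild enough to leave the pyranone ring closed.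

Step 15
Reactants: 23 7-(benzyloxy)chromone; 24 3,4-bis(benzyloxy)phenylboronic acid
Product: 25 (2S)-7-(benzyloxy)-2-[3,4-bis(benzyloxy)phenyl]chroman-4-one
Conditions: Pd(OCOCF3)2 (5 mol %), (R)-t-BuPyOx [(R)-4-tert-butyl-2-(pyridin-2-yl)-4,5-dihydrooxazole] (6 mol %), NH4PF6 (30 mol %), H2O (5 equiv), ClCH2CH2Cl, 60 °C
Reagents that add atoms: none
Why: Palladium-catalysed asymmetric conjugate addition of an arylboronic acid to a chromone, in which the chiral pyridine–oxazoline ligand chooses the face of C2 and sets the (2S) centre under conditions that do not open the flavanone.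

Step 16
Reactants: 25 (2S)-flavanone
Product: 26 (2S)-7-(benzyloxy)-2-[3,4-bis(benzyloxy)phenyl]-2H-chromen-4-yl trifluoromethanesulfonate
Conditions: Tf2O, 2,6-di-tert-butyl-4-methylpyridine, CH2Cl2, 0 °C → rt
Reagents that add atoms: trifluoromethanesulfonic anhydride, O=S(=O)(OS(=O)(=O)C(F)(F)F)C(F)(F)F
Why: Enol triflate formation by O-sulfonylation of the electron-rich aryl ketone and loss of a C3 proton to a hindered pyridine, which avoids a free enolate and with it ring opening to the chalcone and racemisation at C2.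

Step 17
Reactants: 26 enol triflate
Product: 27 (2S)-7-(benzyloxy)-2-[3,4-bis(benzyloxy)phenyl]-4-(4,4,5,5-tetramethyl-1,3,2-dioxaborolan-2-yl)-2H-chromene
Conditions: B2pin2, PdCl2(PPh3)2 (3 mol %), PPh3 (6 mol %), KOPh, PhMe, 50 °C
Reagents that add atoms: bis(pinacolato)diboron, CC1(C)OB(OC1(C)C)B1OC(C)(C)C(C)(C)O1
Why: Miyaura borylation of an alkenyl triflate, which replaces the triflate by boron without touching C2.

Step 18
Reactants: 21 bromide; 27 flavenyl boronate
Product: 28 nona-O-benzyl-fisetinidol-(4β→8)-catechin carrying at C6 of ring D the (2S)-7,3',4'-tri-O-benzylflav-3-en-4-yl group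
Conditions: Pd(OAc)2 (5 mol %), SPhos (10 mol %), K3PO4, PhMe/H2O 10:1, 90 °C
Reagents that add atoms: none
Why: Suzuki–Miyaura coupling, for which a bulky dialkylbiarylphosphine is the established answer to an electron-rich aryl bromide flanked by two ortho alkoxy groups.

Step 19
Reactants: 28 4-arylflav-3-ene
Product: 30 dodeca-O-benzyl-fisetinidol-(4β→8)-catechin-(6→4α)-fisetinidol (lower 3-OH free), via alkylborane 29 (not isolated)
Conditions: BH3·THF (excess), THF, 0 °C → rt; then NaOH (aq), H2O2 (30 %), 0 °C → rt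
Reagents that add atoms: hydrogen peroxide, OO; borane–tetrahydrofuran, B.C1CCOC1 (its boron stays only in 29)
Why: Hydroboration–oxidation, in which boron goes to C3 (the alkene carbon remote from the two aryl groups on C4) and B–H adds syn from the face opposite ring H on C2, so that after oxidation with retention the 3-hydroxyl is trans to ring H and trans to ring D (2,3-trans-3,4-trans, C3 and C4 of the lower unit set here), as established for flav-3-enes.

Step 20
Reactants: 30 dodeca-O-benzyl trimer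
Product: 31 fisetinidol-(4β→8)-catechin-(6→4α)-fisetinidol (CNP0289228.2)
Conditions: H2 (1 atm), Pd(OH)2/C, THF/MeOH/H2O, rt
Reagents that add atoms: none
Why: Hydrogenolysis of benzyl ethers over Pd(OH)2/C under neutral conditions removes all twelve benzyl groups and leaves the interflavan C–C bonds, the pyran C–O bonds and every stereocentre intact.

**Compound list**

1 | (+)-catechin | Oc1cc(O)c2c(c1)O[C@H](c1ccc(O)c(O)c1)[C@@H](O)C2 | starting material
2 | 5,7,3',4'-tetra-O-benzyl-(+)-catechin | c1c(OCc9ccccc9)cc(OCc9ccccc9)c2c1O[C@H](c1ccc(OCc9ccccc9)c(OCc9ccccc9)c1)[C@@H](O)C2 | intermediate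
3 | 3,5,7,3',4'-penta-O-benzyl-(+)-catechin | c1c(OCc9ccccc9)cc(OCc9ccccc9)c2c1O[C@H](c1ccc(OCc9ccccc9)c(OCc9ccccc9)c1)[C@@H](OCc9ccccc9)C2 | intermediate
4 | 8-bromo-penta-O-benzylcatechin | Brc1c(OCc9ccccc9)cc(OCc9ccccc9)c2c1O[C@H](c1ccc(OCc9ccccc9)c(OCc9ccccc9)c1)[C@@H](OCc9ccccc9)C2 | intermediate
5 | 8-lithio-penta-O-benzylcatechin | [Li]c1c(OCc9ccccc9)cc(OCc9ccccc9)c2c1O[C@H](c1ccc(OCc9ccccc9)c(OCc9ccccc9)c1)[C@@H](OCc9ccccc9)C2 | intermediate
6 | 8-formyl-penta-O-benzylcatechin | O=Cc1c(OCc9ccccc9)cc(OCc9ccccc9)c2c1O[C@H](c1ccc(OCc9ccccc9)c(OCc9ccccc9)c1)[C@@H](OCc9ccccc9)C2 | intermediate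
7 | 8-formyl-3,5,3',4'-tetra-O-benzylcatechin | O=Cc1c(O)cc(OCc9ccccc9)c2c1O[C@H](c1ccc(OCc9ccccc9)c(OCc9ccccc9)c1)[C@@H](OCc9ccccc9)C2 | intermediate
8 | 6-bromo-8-formyl-3,5,3',4'-tetra-O-benzylcatechin | O=Cc1c(O)c(Br)c(OCc9ccccc9)c2c1O[C@H](c1ccc(OCc9ccccc9)c(OCc9ccccc9)c1)[C@@H](OCc9ccccc9)C2 | intermediate
9 | 3,4-bis(benzyloxy)benzaldehyde | O=Cc1ccc(OCc2ccccc2)c(OCc2ccccc2)c1 | starting material
10 | 1,2-bis(benzyloxy)-4-ethynylbenzene | C#Cc1ccc(OCc2ccccc2)c(OCc2ccccc2)c1 | intermediate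
11 | chlorodiisopropylsilane | CC(C)[SiH](Cl)C(C)C | starting material
12 | (E)-[2-(3,4-bis(benzyloxy)phenyl)ethenyl]chlorodiisopropylsilane | CC(C)[Si](Cl)(C(C)C)/C=C/c1ccc(OCc2ccccc2)c(OCc2ccccc2)c1 | intermediate
13 | 6-bromo-8-formyl-3,5,3',4'-tetra-O-benzylcatechin 7-O-[(E)-styryl(diisopropyl)silyl] ether (styryl = 3,4-bis(benzyloxy)styryl) | O=Cc1c(O[Si](C(C)C)(C(C)C)/C=C/c3ccc(OCc9ccccc9)c(OCc9ccccc9)c3)c(Br)c(OCc9ccccc9)c2c1O[C@H](c1ccc(OCc9ccccc9)c(OCc9ccccc9)c1)[C@@H](OCc9ccccc9)C2 | intermediate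
14 | 4-bromoresorcinol | Oc1ccc(Br)c(O)c1 | starting material
15 | 5-(benzyloxy)-2-bromophenol | Oc1cc(OCc2ccccc2)ccc1Br | intermediate
16 | lithium 5-(benzyloxy)-2-lithiophenoxide | [Li]Oc1cc(OCc2ccccc2)ccc1[Li] | intermediate
17 | catechin C8 benzhydrol with free ring A phenol, O7 styryl(diisopropyl)silyl tether and C6 bromine (carbinol epimers) | OC(c1ccc(OCc9ccccc9)cc1O)c1c(O[Si](C(C)C)(C(C)C)/C=C/c3ccc(OCc9ccccc9)c(OCc9ccccc9)c3)c(Br)c(OCc9ccccc9)c2c1O[C@H](c1ccc(OCc9ccccc9)c(OCc9ccccc9)c1)[C@@H](OCc9ccccc9)C2 | intermediate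
18 | ring A ortho-quinone methide of 17 | O=C1C=C(OCc9ccccc9)C=CC1=Cc1c(O[Si](C(C)C)(C(C)C)/C=C/c3ccc(OCc9ccccc9)c(OCc9ccccc9)c3)c(Br)c(OCc9ccccc9)c2c1O[C@H](c1ccc(OCc9ccccc9)c(OCc9ccccc9)c1)[C@@H](OCc9ccccc9)C2 | intermediate
19 | cycloadduct: upper 2,3-trans-3,4-cis flavan unit on catechin C8 with C3–Si(i-Pr)2–O7 bridge, 6-bromo | O(Cc9ccccc9)c1ccc2c(c1)O[C@H](c1ccc(OCc9ccccc9)c(OCc9ccccc9)c1)[C@@H]3[C@H]2c1c(O[Si]3(C(C)C)C(C)C)c(Br)c(OCc9ccccc9)c2c1O[C@H](c1ccc(OCc9ccccc9)c(OCc9ccccc9)c1)[C@@H](OCc9ccccc9)C2 | intermediate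
20 | 6-bromo-[7,3',4'-tri-O-benzylfisetinidol]-(4β→8)-[3,5,3',4'-tetra-O-benzylcatechin] | O(Cc9ccccc9)c1ccc2c(c1)O[C@H](c1ccc(OCc9ccccc9)c(OCc9ccccc9)c1)[C@@H](O)[C@H]2c1c(O)c(Br)c(OCc9ccccc9)c2c1O[C@H](c1ccc(OCc9ccccc9)c(OCc9ccccc9)c1)[C@@H](OCc9ccccc9)C2 | intermediate
21 | 6-bromo-nona-O-benzyl-fisetinidol-(4β→8)-catechin | O(Cc9ccccc9)c1ccc2c(c1)O[C@H](c1ccc(OCc9ccccc9)c(OCc9ccccc9)c1)[C@@H](OCc9ccccc9)[C@H]2c1c(OCc9ccccc9)c(Br)c(OCc9ccccc9)c2c1O[C@H](c1ccc(OCc9ccccc9)c(OCc9ccccc9)c1)[C@@H](OCc9ccccc9)C2 | intermediate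
22 | 7-hydroxychromone | O=c1ccoc2cc(O)ccc12 | starting material
23 | 7-(benzyloxy)chromone | O=c1ccoc2cc(OCc3ccccc3)ccc12 | intermediate
24 | 3,4-bis(benzyloxy)phenylboronic acid | OB(O)c1ccc(OCc2ccccc2)c(OCc2ccccc2)c1 | starting material
25 | (2S)-7-(benzyloxy)-2-[3,4-bis(benzyloxy)phenyl]chroman-4-one | O=C1C[C@@H](c2ccc(OCc3ccccc3)c(OCc3ccccc3)c2)Oc2cc(OCc3ccccc3)ccc12 | intermediate
26 | (2S)-7-(benzyloxy)-2-[3,4-bis(benzyloxy)phenyl]-2H-chromen-4-yl triflate | O=S(=O)(OC1=C[C@@H](c2ccc(OCc3ccccc3)c(OCc3ccccc3)c2)Oc2cc(OCc3ccccc3)ccc12)C(F)(F)F | intermediate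
27 | (2S)-7-(benzyloxy)-2-[3,4-bis(benzyloxy)phenyl]-2H-chromen-4-ylboronic acid pinacol ester | CC1(C)OB(OC1(C)C)C1=C[C@@H](c2ccc(OCc3ccccc3)c(OCc3ccccc3)c2)Oc2cc(OCc3ccccc3)ccc12 | intermediate
28 | nona-O-benzyl-fisetinidol-(4β→8)-catechin with (2S)-7,3',4'-tri-O-benzylflav-3-en-4-yl at C6 | O(Cc9ccccc9)c1ccc2c(c1)O[C@H](c1ccc(OCc9ccccc9)c(OCc9ccccc9)c1)[C@@H](OCc9ccccc9)[C@H]2c1c(OCc9ccccc9)c(C4=C[C@@H](c5ccc(OCc9ccccc9)c(OCc9ccccc9)c5)Oc5cc(OCc9ccccc9)ccc45)c(OCc9ccccc9)c2c1O[C@H](c1ccc(OCc9ccccc9)c(OCc9ccccc9)c1)[C@@H](OCc9ccccc9)C2 | intermediate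
29 | C3 alkylborane of the lower unit (boron trans to ring H, H4 syn to boron) | O(Cc9ccccc9)c1ccc2c(c1)O[C@H](c1ccc(OCc9ccccc9)c(OCc9ccccc9)c1)[C@@H](OCc9ccccc9)[C@H]2c1c(OCc9ccccc9)c([C@@H]4c5ccc(OCc9ccccc9)cc5O[C@H](c5ccc(OCc9ccccc9)c(OCc9ccccc9)c5)[C@H]4B)c(OCc9ccccc9)c2c1O[C@H](c1ccc(OCc9ccccc9)c(OCc9ccccc9)c1)[C@@H](OCc9ccccc9)C2 | intermediate
30 | dodeca-O-benzyl-fisetinidol-(4β→8)-catechin-(6→4α)-fisetinidol, lower 3-OH free | O(Cc9ccccc9)c1ccc2c(c1)O[C@H](c1ccc(OCc9ccccc9)c(OCc9ccccc9)c1)[C@@H](OCc9ccccc9)[C@H]2c1c(OCc9ccccc9)c([C@@H]4c5ccc(OCc9ccccc9)cc5O[C@H](c5ccc(OCc9ccccc9)c(OCc9ccccc9)c5)[C@H]4O)c(OCc9ccccc9)c2c1O[C@H](c1ccc(OCc9ccccc9)c(OCc9ccccc9)c1)[C@@H](OCc9ccccc9)C2 | intermediate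
31 | fisetinidol-(4β→8)-catechin-(6→4α)-fisetinidol; upper unit (2R,3S,4R), catechin (2R,3S), lower unit (2R,3S,4S) | Oc1ccc2c(c1)O[C@H](c1ccc(O)c(O)c1)[C@@H](O)[C@H]2c1c(O)c([C@@H]2c3ccc(O)cc3O[C@H](c3ccc(O)c(O)c3)[C@H]2O)c(O)c2c1O[C@H](c1ccc(O)c(O)c1)[C@@H](O)C2 | target

**Totals.** Total steps: 20. Longest linear sequence: 13 steps (1, 2, 3, 4, 5, 8, 10, 11, 12, 13, 18, 19, 20).

**Steps most likely to fail**

Step 11. The beta-silyl benzylic cation may shed silicon before O1 closes, leaving an open-chain alkene, or the two faces of the methide may be poorly differentiated by the catalyst. The fallback uses the classical flavan-3,4-diol condensation; it sets out from 3 and returns at 21. Purchased (+)-fustin [(2R,3R)-3,7,3',4'-tetrahydroxyflavan-4-one] is benzylated on its three phenols (BnBr, K2CO3, DMF) to 7,3',4'-tri-O-benzylfustin F1. NaBH4 reduces F1 to the 2,3-trans-3,4-trans flavan-3,4-diol F2. BF3·OEt2 in CH2Cl2 at low temperature ionises F2 at C4, and the cation arylates C8 of 3 (used in excess). Both C4 epimers must be expected, with the 3,4-trans one likely ahead, so the 3,4-cis alcohol F3 has to be separated by chromatography. F3 is benzylated (NaH, BnBr) to the nonabenzyl ether F4, and NBS then brominates C6, the one open position of ring D, to give 21.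

Step 12. Fluoride- or base-activated silicon may expel the O1 aryloxide, which can lie antiperiplanar to the C3–Si bond, and so tear ring C open; alternatively the hindered silicon may resist oxidation. The fallback changes the tether to a diphenylsilylene bridge, which is oxidised faster and without fluoride; it sets out from 8 and 10 and returns at 20. Alkyne 10 is hydrosilylated with purchased chlorodiphenylsilane under the conditions of step 7 to (E)-[2-(3,4-bis(benzyloxy)phenyl)ethenyl]chlorodiphenylsilane F5. F5 silylates 8 to the aldehyde silyl ether F6. Addition of 16 at −78 °C with a cold quench gives the benzhydrol F7, and the acid-catalysed cycloaddition of step 11 gives the diphenylsilylene-bridged cycloadduct F8. H2O2/KHCO3 in THF/MeOH at room temperature then oxidises the aryloxy(diphenyl)silane to 20.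

Step 18. Oxidative addition at the bromide flanked by two benzyloxy groups may be slow enough that protodeboronation of 27 wins. The fallback replaces cross-coupling by carbonyl addition and dehydration, the classical route to 4-arylflav-3-enes; it sets out from 21 and returns at 28. Bromine–lithium exchange on 21 (n-BuLi, THF, −78 °C) gives the C6 aryllithium F9. F9 is added to flavanone 25 precomplexed with CeCl3 to suppress enolisation, giving the tertiary benzylic alcohol F10. A trace of TsOH in toluene dehydrates F10 to 28.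

**Further compounds**

F1 | step 11 | 7,3',4'-tri-O-benzyl-(+)-fustin | O=C1c2ccc(OCc3ccccc3)cc2O[C@H](c2ccc(OCc3ccccc3)c(OCc3ccccc3)c2)[C@H]1O
F2 | step 11 | (2R,3S,4R)-7,3',4'-tri-O-benzylflavan-3,4-diol | O[C@@H]1c2ccc(OCc3ccccc3)cc2O[C@H](c2ccc(OCc3ccccc3)c(OCc3ccccc3)c2)[C@H]1O
F3 | step 11 | [7,3',4'-tri-O-benzylfisetinidol]-(4β→8)-[penta-O-benzylcatechin], upper 3-OH free | O(Cc9ccccc9)c1ccc2c(c1)O[C@H](c1ccc(OCc9ccccc9)c(OCc9ccccc9)c1)[C@@H](O)[C@H]2c1c(OCc9ccccc9)cc(OCc9ccccc9)c2c1O[C@H](c1ccc(OCc9ccccc9)c(OCc9ccccc9)c1)[C@@H](OCc9ccccc9)C2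
F4 | step 11 | nona-O-benzyl-fisetinidol-(4β→8)-catechin | O(Cc9ccccc9)c1ccc2c(c1)O[C@H](c1ccc(OCc9ccccc9)c(OCc9ccccc9)c1)[C@@H](OCc9ccccc9)[C@H]2c1c(OCc9ccccc9)cc(OCc9ccccc9)c2c1O[C@H](c1ccc(OCc9ccccc9)c(OCc9ccccc9)c1)[C@@H](OCc9ccccc9)C2
F5 | step 12 | (E)-[2-(3,4-bis(benzyloxy)phenyl)ethenyl]chlorodiphenylsilane | Cl[Si](c1ccccc1)(c1ccccc1)/C=C/c1ccc(OCc2ccccc2)c(OCc2ccccc2)c1
F6 | step 12 | 6-bromo-8-formyl-3,5,3',4'-tetra-O-benzylcatechin 7-O-[(E)-styryl(diphenyl)silyl] ether | O=Cc1c(O[Si](c7ccccc7)(c7ccccc7)/C=C/c3ccc(OCc9ccccc9)c(OCc9ccccc9)c3)c(Br)c(OCc9ccccc9)c2c1O[C@H](c1ccc(OCc9ccccc9)c(OCc9ccccc9)c1)[C@@H](OCc9ccccc9)C2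
F7 | step 12 | diphenylsilyl analogue of benzhydrol 17 | OC(c1ccc(OCc9ccccc9)cc1O)c1c(O[Si](c7ccccc7)(c7ccccc7)/C=C/c3ccc(OCc9ccccc9)c(OCc9ccccc9)c3)c(Br)c(OCc9ccccc9)c2c1O[C@H](c1ccc(OCc9ccccc9)c(OCc9ccccc9)c1)[C@@H](OCc9ccccc9)C2
F8 | step 12 | diphenylsilylene-bridged analogue of cycloadduct 19 | O(Cc9ccccc9)c1ccc2c(c1)O[C@H](c1ccc(OCc9ccccc9)c(OCc9ccccc9)c1)[C@@H]3[C@H]2c1c(O[Si]3(c7ccccc7)c7ccccc7)c(Br)c(OCc9ccccc9)c2c1O[C@H](c1ccc(OCc9ccccc9)c(OCc9ccccc9)c1)[C@@H](OCc9ccccc9)C2
F9 | step 18 | 6-lithio-nona-O-benzyl-fisetinidol-(4β→8)-catechin | O(Cc9ccccc9)c1ccc2c(c1)O[C@H](c1ccc(OCc9ccccc9)c(OCc9ccccc9)c1)[C@@H](OCc9ccccc9)[C@H]2c1c(OCc9ccccc9)c([Li])c(OCc9ccccc9)c2c1O[C@H](c1ccc(OCc9ccccc9)c(OCc9ccccc9)c1)[C@@H](OCc9ccccc9)C2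
F10 | step 18 | tertiary 4-aryl-flavan-4-ol from F9 and 25 (C4 epimers of the lower unit) | O(Cc9ccccc9)c1ccc2c(c1)O[C@H](c1ccc(OCc9ccccc9)c(OCc9ccccc9)c1)[C@@H](OCc9ccccc9)[C@H]2c1c(OCc9ccccc9)c(C4(O)C[C@@H](c5ccc(OCc9ccccc9)c(OCc9ccccc9)c5)Oc5cc(OCc9ccccc9)ccc45)c(OCc9ccccc9)c2c1O[C@H](c1ccc(OCc9ccccc9)c(OCc9ccccc9)c1)[C@@H](OCc9ccccc9)C2
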